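**Retrosynthetic overview**

1. Numbering (terpenoid): ring A = C1–C5 and C10 (C3 carbinol, C4 gem-dimethyl); ring B = C5–C10 (C5=C6 alkene, C8 CHMe, C9 quaternary, C10 ring-fusion CH); C11 = OCH2. The last disconnections are the C3 carbinol (from the C3 ketone, reagent-controlled reduction) and the C11–O aryl ether (intact isofraxidin, redox condensation).
2. The 4,4-dimethyl-5-ene unit is the mark of deconjugative C4-methylation of a 4-methyl-4-en-3-one, so ring A is traced back to a bicyclic enone.
3. Key disconnection: the enone is cut at C1–C2 and C4–C5 into methyl 3-oxopentanoate (C2–C3–C4 plus one C4 methyl) and a ring B 2-methylenecyclohexanone (C1=C10–C5=O). This is a [3+3] Michael/aldol-condensation/decarboxylation annulation.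
4. Enabling feature: in ring A the oxygenated C3 lies between C2 and C4 (a ketone with two nucleophilic α-carbons), while C1 and the sp2 ring-fusion carbon C5 are 1,3-related through C10 (an α-methylene ketone with two electrophilic carbons); C10 stays epimerisable.
5. Ring B comes first, from 2-methylcyclohex-2-en-1-one: asymmetric conjugate methylation with formaldehyde trapping sets C8 and C9, then methylenation and allylic oxidation move the carbonyl to C5. Ring order: ring B (purchased carbocycle), ring A (key step), coumarin attached intact.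

Key step: step 6

Remark: isofraxidin, 2-methylcyclohex-2-en-1-one and methyl 3-oxopentanoate are taken as purchased; the coumarin is introduced late because its lactone would not survive the enolate chemistry of steps 1 to 7.

**Step 1**
Reactants: 1 2-methylcyclohex-2-en-1-one
Product: 3 (2S,3S)-2-(hydroxymethyl)-2,3-dimethylcyclohexan-1-one, via bromomagnesium enolate 2 (not isolated)
Conditions: MeMgBr, Cu(OTf)2 (cat.), chiral hydroxyalkyl N-heterocyclic carbene ligand (from its imidazolinium salt; enantiomer that gives the 3S centre), Et2O, −30 °C; then monomeric CH2O in THF, −78 → −30 °C; aq. NH4Cl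
Reagents that add atoms: methylmagnesium bromide (C[Mg]Br); formaldehyde (C=O)
Why: Copper-catalysed asymmetric conjugate addition to the 2-substituted enone gives the fully substituted magnesium enolate regiospecifically, with the ligand fixing the methyl-bearing centre (C8), and the aldol addition to formaldehyde should occur anti to that neighbouring methyl group, which sets the quaternary centre C9 with the two methyl groups cis.

**Step 2**
Reactants: 3 (2S,3S)-2-(hydroxymethyl)-2,3-dimethylcyclohexan-1-one
Product: 4 (2S,3S)-2,3-dimethyl-2-({[tri(propan-2-yl)silyl]oxy}methyl)cyclohexan-1-one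
Conditions: TIPSOTf, 2,6-lutidine, CH2Cl2, −78 → 0 °C
Reagents that add atoms: triisopropylsilyl trifluoromethanesulfonate (CC(C)[Si](C(C)C)(C(C)C)OS(=O)(=O)C(F)(F)F)
Why: Silylation of the neopentyl primary alcohol with a silyl triflate is fast at low temperature, and the base-stable silyl ether blocks retro-aldol loss of formaldehyde in the steps that follow without touching a stereocentre.

**Step 3**
Reactants: 4 (2S,3S)-2,3-dimethyl-2-({[tri(propan-2-yl)silyl]oxy}methyl)cyclohexan-1-one
Product: 5 triisopropyl{[(1R,6S)-1,6-dimethyl-2-methylidenecyclohexyl]methoxy}silane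
Conditions: Ph3PCH3Br, KOtBu, toluene, 90 °C
Reagents that add atoms: methyltriphenylphosphonium bromide (C[P+](c1ccccc1)(c1ccccc1)c1ccccc1.[Br-])
Why: Wittig methylenation with the lithium-free ylide, generated in the flask from the phosphonium salt and KOtBu, at elevated temperature is the standard answer to a ketone flanked by a quaternary carbon, and the only enolisable position (the C5 methylene) carries no stereocentre.

**Step 4**
Reactants: 5 triisopropyl{[(1R,6S)-1,6-dimethyl-2-methylidenecyclohexyl]methoxy}silane
Product: 6 (3R,4S)-3,4-dimethyl-2-methylidene-3-({[tri(propan-2-yl)silyl]oxy}methyl)cyclohexan-1-ol (both carbinol epimers)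
Conditions: SeO2 (cat.), t-BuOOH, CH2Cl2, 0 °C → rt
Reagents that add atoms: selenium dioxide (O=[Se]=O); tert-butyl hydroperoxide (CC(C)(C)OO)
Why: Selenium dioxide allylic oxidation runs by an ene reaction at the terminal alkene carbon and a [2,3]-sigmatropic shift, so the oxygen (delivered by selenium dioxide and replenished by the hydroperoxide) is returned to the only allylic carbon that bears hydrogen (C5) with the exocyclic alkene restored; the new carbinol centre is removed in the next step.

**Step 5**
Reactants: 6 (3R,4S)-3,4-dimethyl-2-methylidene-3-({[tri(propan-2-yl)silyl]oxy}methyl)cyclohexan-1-ol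
Product: 7 (3R,4S)-3,4-dimethyl-2-methylidene-3-({[tri(propan-2-yl)silyl]oxy}methyl)cyclohexan-1-one
Conditions: Dess–Martin periodinane, CH2Cl2, rt
Reagents that add atoms: none
Why: Dess–Martin oxidation of the secondary allylic alcohol is mild and neutral, and the quaternary C9 next to the exocyclic alkene prevents isomerisation of the α-methylene ketone to an endocyclic enone.

**Step 6**
Reactants: 7 (3R,4S)-3,4-dimethyl-2-methylidene-3-({[tri(propan-2-yl)silyl]oxy}methyl)cyclohexan-1-one; 8 methyl 3-oxopentanoate
Product: 11 (4aR,5R,6S)-1,5,6-trimethyl-5-({[tri(propan-2-yl)silyl]oxy}methyl)-4,4a,5,6,7,8-hexahydronaphthalen-2(3H)-one, via Michael adduct 9 (not isolated), via enone ester 10 (not isolated)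
Conditions: NaOMe (cat.), MeOH, 0 °C → reflux; then aq. KOH, reflux
Reagents that add atoms: none
Why: Methoxide deprotonates the doubly activated methylene of 8 (future C2), which adds in a Michael fashion to the exocyclic enone terminus of 7 (future C1) and forms the C1–C2 bond; the ethyl-ketone α-carbon (C4) of adduct 9 then adds to the ring B carbonyl (C5) and the ketol loses water into conjugation, which forms the C4–C5 bond as the enone double bond of 10, and hydroxide finally removes the ester by saponification and decarboxylation. The closest known reaction type is the Robinson-type annulation in its β-keto ester/α-methylene ketone variant, a classical [3+3] route to bicyclic enones. Ring A is closed by a 6-(enolendo)-exo-trig aldol addition followed by E1cB dehydration, whereas the competing closure from the ring B α′-carbon (C6) onto the C3 ketone would give a bridged ketol that cannot dehydrate and should revert. The only new stereocentre, C10, is α to a ketone in 9 and γ to the enone afterwards, so it is under thermodynamic control and should settle with the ring A bond equatorial on ring B, cis to the axial C9 methyl group and trans to the CH2OSi group, which is the target arrangement; C8 and C9 are not enolisable and the C2 ester centre disappears on decarboxylation. The step needs regiocontrol in both bond formations: the ester of 8 makes C2 the only Michael donor and leaves the ethyl CH2 as the only carbon that can condense to an enone.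

**Step 7**
Reactants: 11 (4aR,5R,6S)-1,5,6-trimethyl-5-({[tri(propan-2-yl)silyl]oxy}methyl)-4,4a,5,6,7,8-hexahydronaphthalen-2(3H)-one
Product: 12 (4aR,5R,6S)-1,1,5,6-tetramethyl-5-({[tri(propan-2-yl)silyl]oxy}methyl)-3,4,4a,5,6,7-hexahydronaphthalen-2(1H)-one
Conditions: KOtBu (slight excess), t-BuOH/THF, rt; MeI
Reagents that add atoms: iodomethane (CI)
Why: In this deconjugative α-alkylation of an enone, tert-butoxide removes a γ-hydrogen from the C6 methylene (more accessible than the C10 methine next to the quaternary C9) to give the heteroannular dienolate, which is methylated at its α-carbon C4, so that C4 becomes quaternary and the double bond is left at C5=C6 with C10 untouched.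

**Step 8**
Reactants: 12 (4aR,5R,6S)-1,1,5,6-tetramethyl-5-({[tri(propan-2-yl)silyl]oxy}methyl)-3,4,4a,5,6,7-hexahydronaphthalen-2(1H)-one
Product: 13 (4aR,5R,6S)-5-(hydroxymethyl)-1,1,5,6-tetramethyl-3,4,4a,5,6,7-hexahydronaphthalen-2(1H)-one
Conditions: HF·pyridine, THF/pyridine, 0 °C → rt
Reagents that add atoms: none
Why: Fluoride-driven desilylation cleaves the silyl ether under buffered conditions that leave the β,γ-unsaturated ketone, which cannot move into conjugation past the quaternary C4, unchanged.

**Step 9**
Reactants: 13 (4aR,5R,6S)-5-(hydroxymethyl)-1,1,5,6-tetramethyl-3,4,4a,5,6,7-hexahydronaphthalen-2(1H)-one; 14 isofraxidin (7-hydroxy-6,8-dimethoxy-2H-chromen-2-one)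
Product: 15 6,8-dimethoxy-7-{[(1R,2S,8aR)-1,2,5,5-tetramethyl-6-oxo-1,2,3,5,6,7,8,8a-octahydronaphthalen-1-yl]methoxy}-2H-chromen-2-one
Conditions: Bu3P=CHCN (cyanomethylenetributylphosphorane), toluene, 100 °C
Reagents that add atoms: none
Why: In this Mitsunobu-type redox condensation the acidic 7-hydroxyl of the coumarin is a competent pronucleophile and the phosphorane tolerates the heating that SN2 displacement at the neopentyl-type C11 requires, while the hindered ketone and the lactone are inert to the stabilised ylide and no stereocentre is involved.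

**Step 10**
Reactants: 15 6,8-dimethoxy-7-{[(1R,2S,8aR)-1,2,5,5-tetramethyl-6-oxo-1,2,3,5,6,7,8,8a-octahydronaphthalen-1-yl]methoxy}-2H-chromen-2-one
Product: 16 7-{[(1R,2S,6S,8aR)-6-hydroxy-1,2,5,5-tetramethyl-1,2,3,5,6,7,8,8a-octahydronaphthalen-1-yl]methoxy}-6,8-dimethoxy-2H-chromen-2-one (CNP0110107.1)
Conditions: (R)-2-methyl-CBS-oxazaborolidine (cat.), catecholborane, toluene/CH2Cl2, −78 → −30 °C; MeOH, then pH 7 buffer
Reagents that add atoms: none
Why: In the Corey–Bakshi–Shibata reduction the oxazaborolidine binds the ketone on the side of the C2 methylene and away from the quaternary C4, so the (R)-catalyst should deliver hydride to the face that gives the 3S carbinol (the axial alcohol, also the outcome expected for a bulky hydride donor on this ring), while catecholborane at low temperature leaves the lactone and both alkenes alone.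

**Compound list**

1 | 2-methylcyclohex-2-en-1-one | CC1=CCCCC1=O | starting material
2 | bromomagnesium (3S)-2,3-dimethylcyclohex-1-en-1-olate | CC1=C(O[Mg]Br)CCC[C@@H]1C | intermediate (not isolated)
3 | (2S,3S)-2-(hydroxymethyl)-2,3-dimethylcyclohexan-1-one | OC[C@@]1(C)C(=O)CCC[C@@H]1C | intermediate
4 | (2S,3S)-2,3-dimethyl-2-({[tri(propan-2-yl)silyl]oxy}methyl)cyclohexan-1-one | CC(C)[Si](C(C)C)(C(C)C)OC[C@@]1(C)C(=O)CCC[C@@H]1C | intermediate
5 | triisopropyl{[(1R,6S)-1,6-dimethyl-2-methylidenecyclohexyl]methoxy}silane | CC(C)[Si](C(C)C)(C(C)C)OC[C@@]1(C)C(=C)CCC[C@@H]1C | intermediate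
6 | (3R,4S)-3,4-dimethyl-2-methylidene-3-({[tri(propan-2-yl)silyl]oxy}methyl)cyclohexan-1-ol (both carbinol epimers) | CC(C)[Si](C(C)C)(C(C)C)OC[C@@]1(C)C(=C)C(O)CC[C@@H]1C | intermediate
7 | (3R,4S)-3,4-dimethyl-2-methylidene-3-({[tri(propan-2-yl)silyl]oxy}methyl)cyclohexan-1-one | CC(C)[Si](C(C)C)(C(C)C)OC[C@@]1(C)C(=C)C(=O)CC[C@@H]1C | intermediate
8 | methyl 3-oxopentanoate | CCC(=O)CC(=O)OC | starting material
9 | methyl 2-{[(1S,2R,3S)-2,3-dimethyl-6-oxo-2-({[tri(propan-2-yl)silyl]oxy}methyl)cyclohexyl]methyl}-3-oxopentanoate (mixture at the ester-bearing carbon) | CC(C)[Si](C(C)C)(C(C)C)OC[C@@]1(C)[C@H](CC(C(=O)OC)C(=O)CC)C(=O)CC[C@@H]1C | intermediate (not isolated)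
10 | methyl (4aR,5R,6S)-1,5,6-trimethyl-2-oxo-5-({[tri(propan-2-yl)silyl]oxy}methyl)-2,3,4,4a,5,6,7,8-octahydronaphthalene-3-carboxylate (mixture at C3) | CC(C)[Si](C(C)C)(C(C)C)OC[C@@]1(C)[C@@H]2CC(C(=O)OC)C(=O)C(C)=C2CC[C@@H]1C | intermediate (not isolated)
11 | (4aR,5R,6S)-1,5,6-trimethyl-5-({[tri(propan-2-yl)silyl]oxy}methyl)-4,4a,5,6,7,8-hexahydronaphthalen-2(3H)-one | CC(C)[Si](C(C)C)(C(C)C)OC[C@@]1(C)[C@@H]2CCC(=O)C(C)=C2CC[C@@H]1C | intermediate
12 | (4aR,5R,6S)-1,1,5,6-tetramethyl-5-({[tri(propan-2-yl)silyl]oxy}methyl)-3,4,4a,5,6,7-hexahydronaphthalen-2(1H)-one | CC(C)[Si](C(C)C)(C(C)C)OC[C@@]1(C)[C@@H]2CCC(=O)C(C)(C)C2=CC[C@@H]1C | intermediate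
13 | (4aR,5R,6S)-5-(hydroxymethyl)-1,1,5,6-tetramethyl-3,4,4a,5,6,7-hexahydronaphthalen-2(1H)-one | OC[C@@]1(C)[C@@H]2CCC(=O)C(C)(C)C2=CC[C@@H]1C | intermediate
14 | isofraxidin (7-hydroxy-6,8-dimethoxy-2H-chromen-2-one) | COc1cc2ccc(=O)oc2c(OC)c1O | starting material
15 | 6,8-dimethoxy-7-{[(1R,2S,8aR)-1,2,5,5-tetramethyl-6-oxo-1,2,3,5,6,7,8,8a-octahydronaphthalen-1-yl]methoxy}-2H-chromen-2-one | COc1cc2ccc(=O)oc2c(OC)c1OC[C@@]1(C)[C@@H]2CCC(=O)C(C)(C)C2=CC[C@@H]1C | intermediate
16 | 7-{[(1R,2S,6S,8aR)-6-hydroxy-1,2,5,5-tetramethyl-1,2,3,5,6,7,8,8a-octahydronaphthalen-1-yl]methoxy}-6,8-dimethoxy-2H-chromen-2-one | COc1cc2ccc(=O)oc2c(OC)c1OC[C@@]1(C)[C@@H]2CC[C@H](O)C(C)(C)C2=CC[C@@H]1C | target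

**Step count and risks**

Total step count: 10. Longest linear sequence: 10 steps (1 to 16; 8 and 14 enter as purchased partners).

Steps most likely to fail:

Step 9. Substitution at the neopentyl-type C11 is slow, so the activated alcohol may be lost to elimination or rearrangement before the phenoxide attacks, or may not react at all. The fallback sets out from 13 and moves the activation into a separate step: triflic anhydride and 2,6-di-tert-butyl-4-methylpyridine in CH2Cl2 at −78 °C should give [(1R,2S,8aR)-1,2,5,5-tetramethyl-6-oxo-1,2,3,5,6,7,8,8a-octahydronaphthalen-1-yl]methyl trifluoromethanesulfonate F1. This isolated sulfonate is then displaced by the caesium salt of isofraxidin 14 (Cs2CO3, DMF, rt to 40 °C), which returns to the route at 15.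

Step 10. The facial selectivity may be poor if the catalyst preference and the inherent preference of the ring do not reinforce each other, and the hindered ketone may react slowly enough for the coumarin to be attacked. The fallback sets out from 12 and reduces before the coumarin is present, under substrate control: LiBH(s-Bu)3 (L-Selectride) in THF at −78 °C should attack along the equatorial trajectory and give the axial alcohol (2S,4aR,5R,6S)-1,1,5,6-tetramethyl-5-({[tri(propan-2-yl)silyl]oxy}methyl)-1,2,3,4,4a,5,6,7-octahydronaphthalen-2-ol F2. HF·pyridine then frees (2S,4aR,5R,6S)-5-(hydroxymethyl)-1,1,5,6-tetramethyl-1,2,3,4,4a,5,6,7-octahydronaphthalen-2-ol F3, and condensation of its primary hydroxyl with 14 under the conditions of step 9 (the hindered axial secondary hydroxyl should not be activated) comes back to the route at 16.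

Step 1. The methyl Grignard reagent may add with insufficient enantioselectivity, and the hindered enolate may give retro-aldol loss or multiple addition of formaldehyde during trapping. The fallback sets out from 1 and separates the two events: Me3Al with copper thiophene-2-carboxylate (Cu(O2CC4H3S)) and a chiral phosphoramidite ligand in Et2O, followed by TMSOTf, should give the isolable silyl enol ether {[(3S)-2,3-dimethylcyclohex-1-en-1-yl]oxy}trimethylsilane F4. A Mukaiyama aldol reaction of F4 with aqueous formaldehyde catalysed by Sc(OTf)3 in THF then comes back to the route at 3.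

**Further compounds**

F1 | step 9 | [(1R,2S,8aR)-1,2,5,5-tetramethyl-6-oxo-1,2,3,5,6,7,8,8a-octahydronaphthalen-1-yl]methyl trifluoromethanesulfonate | O=S(=O)(OC[C@@]1(C)[C@@H]2CCC(=O)C(C)(C)C2=CC[C@@H]1C)C(F)(F)F
F2 | step 10 | (2S,4aR,5R,6S)-1,1,5,6-tetramethyl-5-({[tri(propan-2-yl)silyl]oxy}methyl)-1,2,3,4,4a,5,6,7-octahydronaphthalen-2-ol | CC(C)[Si](C(C)C)(C(C)C)OC[C@@]1(C)[C@@H]2CC[C@H](O)C(C)(C)C2=CC[C@@H]1C
F3 | step 10 | (2S,4aR,5R,6S)-5-(hydroxymethyl)-1,1,5,6-tetramethyl-1,2,3,4,4a,5,6,7-octahydronaphthalen-2-ol | OC[C@@]1(C)[C@@H]2CC[C@H](O)C(C)(C)C2=CC[C@@H]1C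
F4 | step 1 | {[(3S)-2,3-dimethylcyclohex-1-en-1-yl]oxy}trimethylsilane | CC1=C(O[Si](C)(C)C)CCC[C@@H]1C
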